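**Plan**

1. Retrosynthesis first removes two benzyl ethers from the ring B phenols. It then cuts the three aryl–CH3 bonds C3–CH3 and C5–CH3 (ring A) and C5'–CH3 (ring B) in one operation, and last the depside ester C–O bond at C4 of ring A.
2. The enabling feature: C3 and C5 of ring A flank the C4 oxygen, and C5' of ring B lies between the C4' and C6' oxygens. Each is therefore the ortho position of a phenol, where electrophilic bromination places a leaving group. C3' carries chlorine, which is far slower in oxidative addition and is meant to stay.
3. Forward, methyl orsellinate serves for both halves. Ring A arises by 4-O-benzylation, 2-O-methylation, debenzylation and dibromination. Ring B arises by chlorination beside the C-methyl group, bromination between the hydroxyls, dibenzylation and saponification.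
4. The halves are joined through the acid chloride, the three methyl groups enter together by Suzuki–Miyaura coupling with trimethylboroxine, and BCl3 removes the benzyl ethers.
5. No ring is formed and the target has no stereocentre. Control rests on the order of halogenation and on bromide-over-chloride selectivity in the coupling.

Key step: step 10

Remark: prose positions follow the target numbering. Ring A: C1 CO2CH3, C2 OCH3, C4 acyloxy, C6 CH3. Ring B: C1' carbonyl, C2' CH3, C3' Cl, C4' OH, C5' CH3, C6' OH. Compound names carry their own systematic locants. Methyl orsellinate and trimethylboroxine are assumed to be commercially available.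

**Route**

Step 1
Reactants: 1 methyl 2,4-dihydroxy-6-methylbenzoate (methyl orsellinate)
Product: 2 methyl 4-(benzyloxy)-2-hydroxy-6-methylbenzoate
Conditions: BnBr (1.05 equiv), K2CO3, acetone, reflux
Reagents that add atoms: benzyl bromide, BrCc1ccccc1
Why: Williamson etherification should be selective for the 4-OH, because the 2-OH is held in a hydrogen bond to the ester carbonyl and is less acidic and less nucleophilic.

Step 2
Reactants: 2 methyl 4-(benzyloxy)-2-hydroxy-6-methylbenzoate
Product: 3 methyl 4-(benzyloxy)-2-methoxy-6-methylbenzoate
Conditions: MeI (excess), K2CO3, DMF, 50 °C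
Reagents that add atoms: iodomethane, CI
Why: Williamson O-methylation of the remaining hydrogen-bonded phenol should go to completion with excess MeI in a dipolar aprotic solvent, since no other hydroxyl competes.

Step 3
Reactants: 3 methyl 4-(benzyloxy)-2-methoxy-6-methylbenzoate
Product: 4 methyl 4-hydroxy-2-methoxy-6-methylbenzoate
Conditions: H2 (1 atm), Pd/C, EtOAc–MeOH, rt
Reagents that add atoms: none
Why: Catalytic hydrogenolysis cleaves the aryl benzyl ether, and no halogen or other reducible group is present at this stage.

Step 4
Reactants: 4 methyl 4-hydroxy-2-methoxy-6-methylbenzoate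
Product: 5 methyl 3,5-dibromo-4-hydroxy-2-methoxy-6-methylbenzoate
Conditions: NBS (2.1 equiv), MeCN, 0 °C → rt, dark
Reagents that add atoms: N-bromosuccinimide, O=C1CCC(=O)N1Br
Why: Electrophilic aromatic bromination should take C3 and C5, the two carbons ortho to the free phenol, which are also ortho and para to the methoxy group and are the only unsubstituted ring positions.

Step 5
Reactants: 1 methyl 2,4-dihydroxy-6-methylbenzoate (methyl orsellinate)
Product: 6 methyl 3-chloro-4,6-dihydroxy-2-methylbenzoate
Conditions: SO2Cl2 (1.0 equiv), Et2O, 0 °C → rt
Reagents that add atoms: sulfuryl chloride, ClS(Cl)(=O)=O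
Why: Electrophilic aromatic chlorination of a resorcylate ester should prefer the carbon beside the C-methyl group (C3' of the target), para to the hydrogen-bonded hydroxyl, over the more crowded carbon between the two oxygens, and one equivalent at low temperature limits dichlorination.

Step 6
Reactants: 6 methyl 3-chloro-4,6-dihydroxy-2-methylbenzoate
Product: 7 methyl 3-bromo-5-chloro-2,4-dihydroxy-6-methylbenzoate
Conditions: NBS (1.05 equiv), MeCN, 0 °C, dark
Reagents that add atoms: N-bromosuccinimide, O=C1CCC(=O)N1Br
Why: Electrophilic aromatic bromination can only take the single remaining ring carbon, which lies between the two hydroxyls (C5' of the target) and is activated by both.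

Step 7
Reactants: 7 methyl 3-bromo-5-chloro-2,4-dihydroxy-6-methylbenzoate
Product: 8 methyl 2,4-bis(benzyloxy)-3-bromo-5-chloro-6-methylbenzoate
Conditions: BnBr (2.5 equiv), K2CO3, DMF, 60 °C
Reagents that add atoms: benzyl bromide, BrCc1ccccc1
Why: Twofold Williamson benzylation should succeed because the flanking halogens make both phenols acidic and the primary benzylic bromide is an unhindered electrophile.

Step 8
Reactants: 8 methyl 2,4-bis(benzyloxy)-3-bromo-5-chloro-6-methylbenzoate
Product: 9 2,4-bis(benzyloxy)-3-bromo-5-chloro-6-methylbenzoic acid
Conditions: KOH (excess), DMSO–H2O (4:1), 100 °C; then 1 M HCl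
Reagents that add atoms: potassium hydroxide, [K+].[OH-]
Why: Saponification of the ester between two ortho substituents needs poorly solvated hydroxide in hot aqueous DMSO, conditions under which the benzyl ethers and the unactivated aryl halides meta to the ester are stable.

Step 9
Reactants: 9 2,4-bis(benzyloxy)-3-bromo-5-chloro-6-methylbenzoic acid; 5 methyl 3,5-dibromo-4-hydroxy-2-methoxy-6-methylbenzoate
Product: 11 methyl 4-{[2,4-bis(benzyloxy)-3-bromo-5-chloro-6-methylbenzoyl]oxy}-3,5-dibromo-2-methoxy-6-methylbenzoate, via acid chloride 10 (not isolated)
Conditions: (COCl)2, DMF (cat.), CH2Cl2, 0 °C → rt, evaporate; then 5, Et3N, DMAP (0.2 equiv), CH2Cl2, 0 → 40 °C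
Reagents that add atoms: none
Why: Acid chloride formation under Vilsmeier catalysis followed by DMAP-catalysed acylation of the acidic 2,6-dibromophenol (fully ionised by Et3N) uses the most reactive acyl donor for a pairing that is hindered on both sides.

Step 10
Reactants: 11 methyl 4-{[2,4-bis(benzyloxy)-3-bromo-5-chloro-6-methylbenzoyl]oxy}-3,5-dibromo-2-methoxy-6-methylbenzoate; 12 trimethylboroxine
Product: 13 methyl 4-{[2,4-bis(benzyloxy)-5-chloro-3,6-dimethylbenzoyl]oxy}-2-methoxy-3,5,6-trimethylbenzoate
Conditions: trimethylboroxine (4 equiv), PdCl2(dppf)·CH2Cl2 (15 mol %; dppf = 1,1'-bis(diphenylphosphino)ferrocene), anhydrous K2CO3 (9 equiv), 1,4-dioxane, 100 °C, argon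
Reagents that add atoms: trimethylboroxine (12), CB1OB(C)OB(C)O1
Why: PdCl2(dppf) is reduced in the flask to zerovalent palladium, which inserts into a C–Br bond; the carbonate-activated boroxine hands over a methyl group and reductive elimination forms the aryl–CH3 bond, the cycle running three times to build C3–CH3, C5–CH3 and C5'–CH3. The closest known reaction is the Suzuki–Miyaura methylation of aryl bromides with trimethylboroxine, which is established for bromides with two ortho substituents. No ring is closed and no stereocentre is created. The step needs chemoselectivity for the three C–Br bonds over the C3'–Cl bond; this rests on the weaker C–Br bond and on a bisphosphine catalyst that inserts only slowly into an electron-rich aryl chloride flanked by a methyl and a benzyloxy group. The depside ester and the methyl ester are each shielded by two ortho substituents and meet only anhydrous carbonate, and the benzyl ethers are inert. The wide bite angle of dppf speeds reductive elimination, which should limit protodebromination at the crowded carbons.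

Step 11
Reactants: 13 methyl 4-{[2,4-bis(benzyloxy)-5-chloro-3,6-dimethylbenzoyl]oxy}-2-methoxy-3,5,6-trimethylbenzoate
Product: 14 methyl 4-[(3-chloro-4,6-dihydroxy-2,5-dimethylbenzoyl)oxy]-2-methoxy-3,5,6-trimethylbenzoate (CNP0231767.0)
Conditions: BCl3 (1 M in CH2Cl2, 5 equiv), pentamethylbenzene (6 equiv), CH2Cl2, −78 °C; then aqueous work-up
Reagents that add atoms: none
Why: Lewis acid cleavage of aryl benzyl ethers by BCl3, with pentamethylbenzene as a non-basic trap for the benzyl cation, should proceed at −78 °C, where the aryl chloride, both esters and the aryl methyl ether are left alone.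

**Compound list**

1 | methyl 2,4-dihydroxy-6-methylbenzoate (methyl orsellinate) | COC(=O)c1c(C)cc(O)cc1O | starting material
2 | methyl 4-(benzyloxy)-2-hydroxy-6-methylbenzoate | COC(=O)c1c(C)cc(OCc2ccccc2)cc1O | intermediate
3 | methyl 4-(benzyloxy)-2-methoxy-6-methylbenzoate | COC(=O)c1c(C)cc(OCc2ccccc2)cc1OC | intermediate
4 | methyl 4-hydroxy-2-methoxy-6-methylbenzoate | COC(=O)c1c(C)cc(O)cc1OC | intermediate
5 | methyl 3,5-dibromo-4-hydroxy-2-methoxy-6-methylbenzoate | COC(=O)c1c(C)c(Br)c(O)c(Br)c1OC | intermediate
6 | methyl 3-chloro-4,6-dihydroxy-2-methylbenzoate | COC(=O)c1c(C)c(Cl)c(O)cc1O | intermediate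
7 | methyl 3-bromo-5-chloro-2,4-dihydroxy-6-methylbenzoate | COC(=O)c1c(C)c(Cl)c(O)c(Br)c1O | intermediate
8 | methyl 2,4-bis(benzyloxy)-3-bromo-5-chloro-6-methylbenzoate | COC(=O)c1c(C)c(Cl)c(OCc2ccccc2)c(Br)c1OCc1ccccc1 | intermediate
9 | 2,4-bis(benzyloxy)-3-bromo-5-chloro-6-methylbenzoic acid | OC(=O)c1c(C)c(Cl)c(OCc2ccccc2)c(Br)c1OCc1ccccc1 | intermediate
10 | 2,4-bis(benzyloxy)-3-bromo-5-chloro-6-methylbenzoyl chloride | ClC(=O)c1c(C)c(Cl)c(OCc2ccccc2)c(Br)c1OCc1ccccc1 | intermediate
11 | methyl 4-{[2,4-bis(benzyloxy)-3-bromo-5-chloro-6-methylbenzoyl]oxy}-3,5-dibromo-2-methoxy-6-methylbenzoate | COC(=O)c1c(C)c(Br)c(OC(=O)c2c(C)c(Cl)c(OCc3ccccc3)c(Br)c2OCc2ccccc2)c(Br)c1OC | intermediate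
12 | trimethylboroxine | CB1OB(C)OB(C)O1 | starting material
13 | methyl 4-{[2,4-bis(benzyloxy)-5-chloro-3,6-dimethylbenzoyl]oxy}-2-methoxy-3,5,6-trimethylbenzoate | COC(=O)c1c(C)c(C)c(OC(=O)c2c(C)c(Cl)c(OCc3ccccc3)c(C)c2OCc2ccccc2)c(C)c1OC | intermediate
14 | methyl 4-[(3-chloro-4,6-dihydroxy-2,5-dimethylbenzoyl)oxy]-2-methoxy-3,5,6-trimethylbenzoate | COC(=O)c1c(C)c(C)c(OC(=O)c2c(C)c(Cl)c(O)c(C)c2O)c(C)c1OC | target

**Totals and risks**

Total step count: 11. Longest linear sequence: 7 steps (steps 1–4 or 5–8, then 9, 10, 11).

Most at risk is step 10. Transmetalation from boron to an arylpalladium bromide with two ortho substituents is slow, so the threefold coupling may stall at partly methylated material or lose bromine by protodebromination. Long heating with carbonate may also begin to cleave the depside ester. The fallback sets out from 11 and replaces the boron reagent by a zinc reagent in a Negishi coupling: Me2Zn (excess), PdCl2(dppf), 1,4-dioxane, 90 °C. Transmetalation from zinc is much faster and needs no base, so the ester is not exposed, and the bisphosphine catalyst should still leave the aryl chloride alone. The fallback comes back to the route at 13 and makes no compound outside the list (F0).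

Second is step 9. Acylation of a weakly nucleophilic 2,6-dibromophenoxide by an acid chloride that itself carries two ortho substituents may be too slow, so the acid chloride may instead be lost to moisture or to slow decomposition on heating. The fallback reverses the order of ester formation and bromination. It sets out from 4, the unhindered and more nucleophilic phenol, which is acylated with acid chloride 10 (made from 9 as in step 9) using Et3N and catalytic DMAP in CH2Cl2. This should give methyl 4-{[2,4-bis(benzyloxy)-3-bromo-5-chloro-6-methylbenzoyl]oxy}-2-methoxy-6-methylbenzoate F1. Ring A of this depside is still activated at C3 and C5 by the methoxy group (ortho and para) and the methyl group. Ring B is fully substituted and the benzyl phenyl rings are far less reactive. NBS (2.2 equiv) with catalytic CF3CO2H in MeCN should therefore brominate both ring A positions, and the fallback comes back to the route at 11.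

Third is step 5. The doubly activated resorcinol ring may be chlorinated with imperfect site control, partly between the two hydroxyls, and may go on to the dichloride. The fallback sets out from 2, the 4-O-benzyl ether already made in step 1, which has only one free phenol and is less prone to over-chlorination. SO2Cl2 (1.0 equiv) in CH2Cl2 at 0 °C should chlorinate para to the free hydrogen-bonded hydroxyl, beside the C-methyl group, to give methyl 4-(benzyloxy)-3-chloro-6-hydroxy-2-methylbenzoate F2. NBS in MeCN then brominates the one open position, ortho to the free hydroxyl, to give methyl 4-(benzyloxy)-3-bromo-5-chloro-2-hydroxy-6-methylbenzoate F3. Benzylation of the remaining phenol (BnBr, K2CO3, DMF, 60 °C) brings the fallback back to the route at 8, bypassing 6 and 7.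

**Further compounds**

F0 | step 10 | none | none
F1 | step 9 | methyl 4-{[2,4-bis(benzyloxy)-3-bromo-5-chloro-6-methylbenzoyl]oxy}-2-methoxy-6-methylbenzoate | COC(=O)c1c(C)cc(OC(=O)c2c(C)c(Cl)c(OCc3ccccc3)c(Br)c2OCc2ccccc2)cc1OC
F2 | step 5 | methyl 4-(benzyloxy)-3-chloro-6-hydroxy-2-methylbenzoate | COC(=O)c1c(C)c(Cl)c(OCc2ccccc2)cc1O
F3 | step 5 | methyl 4-(benzyloxy)-3-bromo-5-chloro-2-hydroxy-6-methylbenzoate | COC(=O)c1c(C)c(Cl)c(OCc2ccccc2)c(Br)c1O
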